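**Plan**

- Cuts: the C6–O vanillate bond; the C8=C14 / C9–OH unit back to a C9 ketone; C1–C5 and C7–C8 of the hydroazulene in one (4+3) step; then C6–C7, C9–C8 and C1=C10 of the open chain, which leaves the oxidative-cleavage product of (S)-terpinen-4-ol.
- Enabling feature: with ring A = C1–C5 and ring B = C1, C5–C10, the atoms C5–C6(O)–C7 form an oxyallyl cation and C1=C10–C9(O)=C8 a 2-silyloxydiene; their termini C5 and C1 are joined by the tether C2–C3–C4, which becomes ring A, so both ring-B oxygens sit on the central carbons of the two components.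
- Forward: the C1–C6 chain comes from terpinen-4-ol; C10/C9, C8 and C7 are added in turn; rings A and B close together in the cycloaddition; then C6–OH, the vanillate, C14 and C9–OH.
- Stereochemistry: C4 from (S)-terpinen-4-ol; C1 and C5 in the cycloaddition under control of C4 (C5 can equilibrate next to the C6 ketone); C6 by hydroxyl-directed hydride delivery from O4; C9 by a [2,3]-sigmatropic shift onto the α face, away from the C1 methyl.
- The chloride is placed on C7 (same oxyallyl cation), so that it arrives with C7 after the acid-sensitive diene is in place.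

Key step: step 8

Remark: atom numbers are those of the plan (C15 = methyl on C1, C14 = exocyclic methylene carbon), β is the face of the bicycle that carries C15, and commercial (S)-terpinen-4-ol is assumed to be used in enantiopure form.

**Route**

Step 1
Reactants: 1 (S)-terpinen-4-ol
Product: 2 (S)-terpinen-4-ol triethylsilyl ether
Conditions: TESOTf, 2,6-lutidine, CH2Cl2, 0 °C to rt
Reagents that add atoms: triethylsilyl trifluoromethanesulfonate, CC[Si](CC)(CC)OS(=O)(=O)C(F)(F)F
Why: Silyl triflate O-silylation of a hindered tertiary alcohol masks O4 against lactol formation, retro-aldol cleavage and later capture of the oxyallyl cation, and touches no stereocentre.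

Step 2
Reactants: 2 (S)-terpinen-4-ol triethylsilyl ether
Product: 3 (S)-3-isopropyl-6-oxo-3-(triethylsilyloxy)heptanoic acid
Conditions: RuCl3·xH2O (cat.), NaIO4, EtOAc/MeCN/H2O, rt
Reagents that add atoms: sodium periodate, [Na+].[O-]I(=O)(=O)=O; water, O
Why: RuO4-catalysed oxidative cleavage of the trisubstituted ring alkene should give the C1 methyl ketone and the C6 carboxylic acid in one operation, the C4 stereocentre being remote from the reacting carbons.

Step 3
Reactants: 3 (S)-3-isopropyl-6-oxo-3-(triethylsilyloxy)heptanoic acid; 4 diethyl [2-(methoxy(methyl)amino)-2-oxoethyl]phosphonate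
Product: 5 (3S,6E)-3-isopropyl-8-[methoxy(methyl)amino]-6-methyl-8-oxo-3-(triethylsilyloxy)oct-6-enoic acid
Conditions: NaH, THF, 0 to 60 °C; then aq. HCl to pH 3
Reagents that add atoms: none
Why: Horner–Wadsworth–Emmons olefination of the methyl ketone (present as its sodium carboxylate) builds C1=C10 with the (E)-isomer expected to predominate because the C2 chain prefers to lie anti to the amide, and the minor (Z)-isomer is removed by chromatography after step 5.

Step 4
Reactants: 5 (3S,6E)-3-isopropyl-8-[methoxy(methyl)amino]-6-methyl-8-oxo-3-(triethylsilyloxy)oct-6-enoic acid; 6 methylmagnesium bromide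
Product: 7 (3S,6E)-3-isopropyl-6-methyl-8-oxo-3-(triethylsilyloxy)non-6-enoic acid
Conditions: THF, −20 to 0 °C; then cold 1 M HCl
Reagents that add atoms: none
Why: Weinreb ketone synthesis, in which the Grignard reagent adds once to the N-methoxy-N-methylamide to give the C9 methyl ketone (C8), while the magnesium carboxylate at C6 is inert.

Step 5
Reactants: 7 (3S,6E)-3-isopropyl-6-methyl-8-oxo-3-(triethylsilyloxy)non-6-enoic acid
Product: 9 (3S,6E)-3-isopropyl-N-methoxy-N,6-dimethyl-8-oxo-3-(triethylsilyloxy)non-6-enamide, via acyl imidazolide 8 (not isolated)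
Conditions: CDI, CH2Cl2, rt; then MeNH(OMe)·HCl, rt
Reagents that add atoms: N,O-dimethylhydroxylamine hydrochloride, CNOC.Cl
Why: Carbonyldiimidazole activation and amidation (acyl substitution) turn the C6 acid into the N-methoxy-N-methylamide that allows a single carbenoid addition in step 7, and the pure (E)-isomer is secured here.

Step 6
Reactants: 9 (3S,6E)-3-isopropyl-N-methoxy-N,6-dimethyl-8-oxo-3-(triethylsilyloxy)non-6-enamide
Product: 10 (3S,6E)-8-(tert-butyldimethylsilyloxy)-3-isopropyl-N-methoxy-N,6-dimethyl-3-(triethylsilyloxy)nona-6,8-dienamide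
Conditions: LiN(i-Pr)2, THF, −78 °C; then TBSOTf, −78 °C
Reagents that add atoms: tert-butyldimethylsilyl trifluoromethanesulfonate, CC(C)(C)[Si](C)(C)OS(=O)(=O)C(F)(F)F
Why: Kinetic enolisation of the enone at the α′-methyl group C8 and O-silylation give the cross-conjugated 2-silyloxydiene with the C1=C10 geometry unchanged, the much less acidic amide being left alone.

Step 7
Reactants: 10 (3S,6E)-8-(tert-butyldimethylsilyloxy)-3-isopropyl-N-methoxy-N,6-dimethyl-3-(triethylsilyloxy)nona-6,8-dienamide; 11 chloroiodomethane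
Product: 12 (4S,7E)-9-(tert-butyldimethylsilyloxy)-1-chloro-4-isopropyl-7-methyl-4-(triethylsilyloxy)deca-7,9-dien-2-one
Conditions: MeLi·LiBr, THF/Et2O, −78 °C; then sat. aq. NH4Cl
Reagents that add atoms: none
Why: Nucleophilic acyl substitution of the Weinreb amide by chloromethyllithium (formed in the flask by iodine–lithium exchange) brings in C7 together with the chloride and stops at the ketone stage, under basic low-temperature conditions that the silyl dienol ether and the silyl ether tolerate.

Step 8
Reactants: 12 (4S,7E)-9-(tert-butyldimethylsilyloxy)-1-chloro-4-isopropyl-7-methyl-4-(triethylsilyloxy)deca-7,9-dien-2-one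
Product: 14 trans-fused cycloadduct (6-ketone; 9-OSi(t-Bu)Me2 enol ether C9=C10; 4β-OSiEt3; 4α-isopropyl; 1β-methyl; 5α-H), via oxyallyl cation 13 (not isolated)
Conditions: i-Pr2NEt, LiClO4 (2.5 M), Et2O, rt, high dilution
Reagents that add atoms: none
Why: The amine removes a C5 proton (Z enolate, C4 syn to O) and LiClO4-assisted loss of chloride from C7 gives the oxyallyl cation C5–C6(O)–C7, which the tethered electron-rich (E)-2-silyloxydiene captures in a concerted asynchronous (4+3) cycloaddition or, at the stepwise limit, by C8-to-C7 attack followed by enolate closure C5-to-C1, both paths ending in the same C6 ketone and C9 silyl enol ether. The closest known reaction type is the intramolecular (4+3) cycloaddition of oxyallyl cations, generated from α-chloro ketones with an amine and LiClO4, onto tethered 1,3-dienes to give hydroazulenones. Ring B (seven-membered) closes by union of the four-carbon and three-carbon components through C7–C8 and C1–C5, and ring A (five-membered) closes in the same event through C1–C5 across the tether C2–C3–C4, formally a 5-exo attack of diene terminus C1 on cation terminus C5. C1 is set by the diene face that the cation reaches: with lithium bridging O6 and O4 the C4–O bond lies near the oxyallyl plane on the C6 side, the isopropyl group occupies the face away from the diene next to H5, and the extended transition state of the (E)-diene then places the C1 methyl syn to O4 and C10 anti to C6. C5 follows from the same extended transition state as the trans ring fusion and, being α to the C6 ketone, can still be corrected by equilibration in step 9. The step needs facial selectivity at C1 relative to C4 and the extended over the compact mode, which the C4 stereocentre next to the cation, the (E) diene geometry and the bulky C9 silyloxy group (held away from the lithium-bound oxyallyl oxygen in the extended mode) are expected to secure, while the hindered amine avoids N-alkylation by the chloromethyl ketone.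

Step 9
Reactants: 14 trans-fused cycloadduct (6-ketone; 9-OSi(t-Bu)Me2 enol ether C9=C10; 4β-OSiEt3; 4α-isopropyl; 1β-methyl; 5α-H)
Product: 15 trans-fused 4β-hydroxy-4α-isopropyl-1β-methyl-bicyclo[5.3.0]decane-6,9-dione (5α-H)
Conditions: 1 M HCl, THF, 0 °C to rt
Reagents that add atoms: none
Why: Acid hydrolysis cleaves the silyl enol ether to the C9 ketone and the tertiary silyl ether to the free C4 hydroxyl needed to direct step 10, and the acidic medium lets C5 settle in the trans-fused arrangement through the C6 enol.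

Step 10
Reactants: 15 trans-fused 4β-hydroxy-4α-isopropyl-1β-methyl-bicyclo[5.3.0]decane-6,9-dione (5α-H)
Product: 16 trans-fused 4β,6α-dihydroxy-4α-isopropyl-1β-methyl-bicyclo[5.3.0]decan-9-one (5α-H)
Conditions: Me4NBH(OAc)3, MeCN/AcOH, −30 to 0 °C
Reagents that add atoms: none
Why: Hydroxyl-directed reduction (Saksena–Evans type), in which the acetoxyborohydride bound to O4 delivers hydride intramolecularly to the β face of the C6 ketone to set the 6α-alcohol, whereas the C9 ketone has no hydroxyl within reach and is not reduced by this mild reagent.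

Step 11
Reactants: 17 vanillic acid
Product: 19 3-methoxy-4-(triisopropylsilyloxy)benzoic acid, via bis-silylated vanillic acid 18 (not isolated)
Conditions: TIPSCl, imidazole, DMF, rt; then AcOH/THF/H2O, rt
Reagents that add atoms: triisopropylsilyl chloride, CC(C)[Si](Cl)(C(C)C)C(C)C
Why: Silylation of phenol and acid followed by selective hydrolysis of the labile silyl ester leaves the phenol as a robust triisopropylsilyl ether (protecting-group installation).

Step 12
Reactants: 16 trans-fused 4β,6α-dihydroxy-4α-isopropyl-1β-methyl-bicyclo[5.3.0]decan-9-one (5α-H); 19 3-methoxy-4-(triisopropylsilyloxy)benzoic acid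
Product: 20 6α-[3-methoxy-4-(triisopropylsilyloxy)benzoyloxy]-4β-hydroxy-4α-isopropyl-1β-methyl-bicyclo[5.3.0]decan-9-one (5α-H)
Conditions: DCC, DMAP, CH2Cl2, 0 °C to rt
Reagents that add atoms: none
Why: Steglich esterification acylates the secondary C6 hydroxyl at oxygen with retention at C6, the tertiary C4 hydroxyl being too hindered to compete.

Step 13
Reactants: 20 6α-[3-methoxy-4-(triisopropylsilyloxy)benzoyloxy]-4β-hydroxy-4α-isopropyl-1β-methyl-bicyclo[5.3.0]decan-9-one (5α-H); 21 N,N-dimethylmethyleneiminium iodide (Eschenmoser's salt)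
Product: 24 8-methylene 9-ketone (6α-aroyloxy; 4β-hydroxy; C8=C14H2), via Mannich base 22 (not isolated), via trimethylammonium iodide 23 (not isolated)
Conditions: LiN(i-Pr)2 (2.2 equiv), THF, −78 °C, then 21, to rt; then MeI, CH2Cl2, rt; then aq. NaHCO3
Reagents that add atoms: none
Why: Eschenmoser methylenation, in which kinetic deprotonation takes place at C8 (C10 is neopentyl-like next to quaternary C1), the enolate undergoes a Mannich reaction with the iminium salt, and quaternisation followed by E1cB loss of trimethylamine gives the α-methylene ketone.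

Step 14
Reactants: 24 8-methylene 9-ketone (6α-aroyloxy; 4β-hydroxy; C8=C14H2)
Product: 25 8-methylene 9-alcohol (both C9 epimers)
Conditions: NaBH4, CeCl3·7H2O, MeOH, −40 °C
Reagents that add atoms: none
Why: Luche reduction converts the enone carbonyl 1,2 without touching the aryl ester, and because hydride is expected to enter mainly from the α face (opposite the axial C1 methyl) both C9 epimers are carried on, the C9 configuration being reset in steps 15 and 16.

Step 15
Reactants: 25 8-methylene 9-alcohol (both C9 epimers)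
Product: 27 C14 phenyl sulfoxide with C8=C9 double bond (sulfur epimers), via 9-O-phenylsulfenate 26 (not isolated)
Conditions: PhSCl, Et3N, CH2Cl2, −78 °C to rt
Reagents that add atoms: benzenesulfenyl chloride, ClSc1ccccc1
Why: O-sulfenylation of the allylic alcohol and spontaneous [2,3]-sigmatropic rearrangement (Mislow–Evans equilibrium, which favours the primary allyl sulfoxide with the trisubstituted ring alkene) funnel both C9 epimers into one constitution and erase the C9 stereocentre.

Step 16
Reactants: 27 C14 phenyl sulfoxide with C8=C9 double bond (sulfur epimers)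
Product: 29 O-triisopropylsilyl ether of the target (9α-hydroxy; C8=C14H2), via 9α-O-phenylsulfenate 28 (not isolated)
Conditions: Et2NH, MeOH, 50 °C
Reagents that add atoms: none
Why: Mislow–Evans rearrangement with a thiophile, in which the sulfoxide oxygen is delivered to C9 by the [2,3] shift on the open α face (the β face is shielded by the axial C1 methyl) and diethylamine cleaves the resulting sulfenate to the 9α-alcohol with the exocyclic C8=C14 double bond.

Step 17
Reactants: 29 O-triisopropylsilyl ether of the target (9α-hydroxy; C8=C14H2)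
Product: 30 CNP0330487.1 (target)
Conditions: Bu4NF, AcOH, THF, 0 °C
Reagents that add atoms: none
Why: Fluoride cleavage of the aryl silyl ether, buffered so that the ester neither migrates nor hydrolyses, frees the phenol without affecting any stereocentre.

**Compound list**

1 | (S)-terpinen-4-ol | CC1=CC[C@](O)(C(C)C)CC1 | starting material
2 | (S)-terpinen-4-ol triethylsilyl ether | CC1=CC[C@](O[Si](CC)(CC)CC)(C(C)C)CC1 | intermediate
3 | (S)-3-isopropyl-6-oxo-3-(triethylsilyloxy)heptanoic acid | CC(=O)CC[C@@](O[Si](CC)(CC)CC)(C(C)C)CC(=O)O | intermediate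
4 | diethyl [2-(methoxy(methyl)amino)-2-oxoethyl]phosphonate | CCOP(=O)(CC(=O)N(C)OC)OCC | starting material
5 | (3S,6E)-3-isopropyl-8-[methoxy(methyl)amino]-6-methyl-8-oxo-3-(triethylsilyloxy)oct-6-enoic acid | CON(C)C(=O)/C=C(\C)CC[C@@](O[Si](CC)(CC)CC)(C(C)C)CC(=O)O | intermediate
6 | methylmagnesium bromide | C[Mg]Br | starting material
7 | (3S,6E)-3-isopropyl-6-methyl-8-oxo-3-(triethylsilyloxy)non-6-enoic acid | CC(=O)/C=C(\C)CC[C@@](O[Si](CC)(CC)CC)(C(C)C)CC(=O)O | intermediate
8 | acyl imidazolide of acid 7 | CC(=O)/C=C(\C)CC[C@@](O[Si](CC)(CC)CC)(C(C)C)CC(=O)n1ccnc1 | intermediate (not isolated)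
9 | (3S,6E)-3-isopropyl-N-methoxy-N,6-dimethyl-8-oxo-3-(triethylsilyloxy)non-6-enamide | CC(=O)/C=C(\C)CC[C@@](O[Si](CC)(CC)CC)(C(C)C)CC(=O)N(C)OC | intermediate
10 | (3S,6E)-8-(tert-butyldimethylsilyloxy)-3-isopropyl-N-methoxy-N,6-dimethyl-3-(triethylsilyloxy)nona-6,8-dienamide | C=C(O[Si](C)(C)C(C)(C)C)/C=C(\C)CC[C@@](O[Si](CC)(CC)CC)(C(C)C)CC(=O)N(C)OC | intermediate
11 | chloroiodomethane | ClCI | starting material
12 | (4S,7E)-9-(tert-butyldimethylsilyloxy)-1-chloro-4-isopropyl-7-methyl-4-(triethylsilyloxy)deca-7,9-dien-2-one (key-step precursor) | C=C(O[Si](C)(C)C(C)(C)C)/C=C(\C)CC[C@@](O[Si](CC)(CC)CC)(C(C)C)CC(=O)CCl | intermediate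
13 | oxyallyl cation C5–C6(O)–C7 derived from 12 (zwitterion) | C=C(O[Si](C)(C)C(C)(C)C)/C=C(\C)CC[C@@](O[Si](CC)(CC)CC)(C(C)C)[CH+]C([O-])=C | intermediate (not isolated)
14 | trans-fused cycloadduct: bicyclo[5.3.0]dec-9-en-6-one with 9-OSi(t-Bu)Me2, 4β-OSiEt3, 4α-isopropyl, 1β-methyl, 5α-H | C1CC(=O)[C@@H]2[C@](C)(CC[C@@]2(O[Si](CC)(CC)CC)C(C)C)C=C1O[Si](C)(C)C(C)(C)C | intermediate
15 | trans-fused 4β-hydroxy-4α-isopropyl-1β-methyl-bicyclo[5.3.0]decane-6,9-dione (5α-H) | C1CC(=O)[C@@H]2[C@](C)(CC[C@@]2(O)C(C)C)CC1=O | intermediate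
16 | trans-fused 4β,6α-dihydroxy-4α-isopropyl-1β-methyl-bicyclo[5.3.0]decan-9-one (5α-H) | C1C[C@H](O)[C@@H]2[C@](C)(CC[C@@]2(O)C(C)C)CC1=O | intermediate
17 | vanillic acid | COc1cc(C(=O)O)ccc1O | starting material
18 | triisopropylsilyl 3-methoxy-4-(triisopropylsilyloxy)benzoate | COc1cc(C(=O)O[Si](C(C)C)(C(C)C)C(C)C)ccc1O[Si](C(C)C)(C(C)C)C(C)C | intermediate (not isolated)
19 | 3-methoxy-4-(triisopropylsilyloxy)benzoic acid | COc1cc(C(=O)O)ccc1O[Si](C(C)C)(C(C)C)C(C)C | intermediate
20 | 6α-[3-methoxy-4-(triisopropylsilyloxy)benzoyloxy]-4β-hydroxy-4α-isopropyl-1β-methyl-bicyclo[5.3.0]decan-9-one (5α-H) | C1C[C@H](OC(=O)c3ccc(O[Si](C(C)C)(C(C)C)C(C)C)c(OC)c3)[C@@H]2[C@](C)(CC[C@@]2(O)C(C)C)CC1=O | intermediate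
21 | N,N-dimethylmethyleneiminium iodide (Eschenmoser's salt) | C[N+](C)=C.[I-] | starting material
22 | Mannich base: 8-(dimethylaminomethyl) derivative of 20 (C8 epimers) | CN(C)CC1C[C@H](OC(=O)c3ccc(O[Si](C(C)C)(C(C)C)C(C)C)c(OC)c3)[C@@H]2[C@](C)(CC[C@@]2(O)C(C)C)CC1=O | intermediate (not isolated)
23 | trimethylammonium iodide of 22 | C[N+](C)(C)CC1C[C@H](OC(=O)c3ccc(O[Si](C(C)C)(C(C)C)C(C)C)c(OC)c3)[C@@H]2[C@](C)(CC[C@@]2(O)C(C)C)CC1=O.[I-] | intermediate (not isolated)
24 | 8-methylene 9-ketone (6α-aroyloxy, 4β-hydroxy, C8=C14H2) | C=C1C[C@H](OC(=O)c3ccc(O[Si](C(C)C)(C(C)C)C(C)C)c(OC)c3)[C@@H]2[C@](C)(CC[C@@]2(O)C(C)C)CC1=O | intermediate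
25 | 8-methylene 9-alcohol, both C9 epimers | C=C1C[C@H](OC(=O)c3ccc(O[Si](C(C)C)(C(C)C)C(C)C)c(OC)c3)[C@@H]2[C@](C)(CC[C@@]2(O)C(C)C)CC1O | intermediate
26 | 9-O-phenylsulfenate of 25 (C9 epimers) | C=C1C[C@H](OC(=O)c3ccc(O[Si](C(C)C)(C(C)C)C(C)C)c(OC)c3)[C@@H]2[C@](C)(CC[C@@]2(O)C(C)C)CC1OSc4ccccc4 | intermediate (not isolated)
27 | C14 phenyl sulfoxide with C8=C9 double bond (sulfur epimers) | C1=C(CS(=O)c4ccccc4)C[C@H](OC(=O)c3ccc(O[Si](C(C)C)(C(C)C)C(C)C)c(OC)c3)[C@@H]2[C@](C)(CC[C@@]2(O)C(C)C)C1 | intermediate
28 | 9α-O-phenylsulfenate with C8=C14H2 | C=C1C[C@H](OC(=O)c3ccc(O[Si](C(C)C)(C(C)C)C(C)C)c(OC)c3)[C@@H]2[C@](C)(CC[C@@]2(O)C(C)C)C[C@@H]1OSc4ccccc4 | intermediate (not isolated)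
29 | O-triisopropylsilyl ether of the target | C=C1C[C@H](OC(=O)c3ccc(O[Si](C(C)C)(C(C)C)C(C)C)c(OC)c3)[C@@H]2[C@](C)(CC[C@@]2(O)C(C)C)C[C@@H]1O | intermediate
30 | CNP0330487.1: (1R,4R,5S,6S,9S)-4β,9α-dihydroxy-4α-isopropyl-1β-methyl-8-methylene-bicyclo[5.3.0]decan-6α-yl 4-hydroxy-3-methoxybenzoate | C=C1C[C@H](OC(=O)c2ccc(O)c(OC)c2)[C@@H]2[C@](C)(CC[C@@]2(O)C(C)C)C[C@@H]1O | target

**Step count and risks**

Total: 17 steps. Longest linear sequence: 16 steps (steps 1–10 and 12–17 from (S)-terpinen-4-ol; step 11 is a one-step side branch).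

Steps most likely to fail:

1. Step 8. The compact transition state could compete with the extended one, giving the wrong diene face at C1. The C5 enolate could also lose the C4 silyloxy group instead of ionising, or the cation could be trapped intermolecularly. Fallback: rings A and B are closed one after the other, starting from amide 10. MeMgBr would give (4S,7E)-9-(tert-butyldimethylsilyloxy)-4-isopropyl-7-methyl-4-(triethylsilyloxy)deca-7,9-dien-2-one F1. Mild acid (PPTS, wet acetone) would unmask the enone to (4S,7E)-4-isopropyl-7-methyl-4-(triethylsilyloxy)dec-7-ene-2,9-dione F2. An intramolecular Michael addition (KOt-Bu cat., t-BuOH/THF, 0 °C; 5-exo, C5 onto C1, C5 under thermodynamic control) would close ring A to the 5-acetyl-1-acetonyl cyclopentane F3. Its kinetic bis-enolate at C7 and C8 (LiN(i-Pr)2, −78 °C) would be coupled oxidatively with CuCl2 to close ring B as the O4-triethylsilyl ether of the bicyclic 6,9-dione F4. The conditions of step 9 then rejoin the route at 15.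

2. Step 16. Facial discrimination in the return [2,3] shift may be poor, or the hindered sulfoxide may resist thiophilic cleavage, which would leave C9 uncontrolled. Fallback: the C9 oxygen is introduced by epoxidation, starting from enone 24. Conjugate reduction with LiBH(s-Bu)3 and trapping of the C8=C9 enolate with PhNTf2 would give the 8-methyl-8-en-9-yl triflate F5. Reduction with Pd(OAc)2/PPh3, HCO2H and Bu3N would give the 8-methyl-8-ene F6. mCPBA (NaHCO3, CH2Cl2) is expected to attack the open α face and give the 8α,9α-epoxide F7. Opening with Cp2TiCl (trivalent titanium, from Cp2TiCl2 and Mn, THF) at the tertiary carbon C8 with loss of a C14 hydrogen would give the 8(14)-en-9α-ol, rejoining the route at 29.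

3. Step 3. Addition of the stabilised phosphonate anion to the ketone carboxylate may be sluggish and E/Z discrimination weak. Fallback: the enone is made by alkynylation and rearrangement, starting from keto acid 3. 1-Propynylmagnesium bromide (excess, THF, 0 °C) would add to the ketone of the magnesium carboxylate to give (3S)-6-hydroxy-3-isopropyl-6-methyl-3-(triethylsilyloxy)non-7-ynoic acid F8. A Meyer–Schuster rearrangement (Ph3PAuNTf2 cat., MeOH, toluene) would give enone acid 7 directly, bypassing 5; the (E)-isomer is again secured at 9.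

Further compounds
F1 | step 8 | (4S,7E)-9-(tert-butyldimethylsilyloxy)-4-isopropyl-7-methyl-4-(triethylsilyloxy)deca-7,9-dien-2-one | C=C(O[Si](C)(C)C(C)(C)C)/C=C(\C)CC[C@@](O[Si](CC)(CC)CC)(C(C)C)CC(C)=O
F2 | step 8 | (4S,7E)-4-isopropyl-7-methyl-4-(triethylsilyloxy)dec-7-ene-2,9-dione | CC(=O)/C=C(\C)CC[C@@](O[Si](CC)(CC)CC)(C(C)C)CC(C)=O
F3 | step 8 | 5-acetyl-1-acetonyl cyclopentane (1β-methyl, 4β-OSiEt3, 4α-isopropyl, 5α-H) | CC(=O)[C@@H]1[C@](C)(CC[C@@]1(O[Si](CC)(CC)CC)C(C)C)CC(C)=O
F4 | step 8 | O4-triethylsilyl ether of dione 15 | C1CC(=O)[C@@H]2[C@](C)(CC[C@@]2(O[Si](CC)(CC)CC)C(C)C)CC1=O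
F5 | step 16 | 8-methyl-8-en-9-yl triflate (6α-aroyloxy, 4β-hydroxy) | C1(=C(C)C[C@H](OC(=O)c3ccc(O[Si](C(C)C)(C(C)C)C(C)C)c(OC)c3)[C@@H]2[C@](C)(CC[C@@]2(O)C(C)C)C1)OS(=O)(=O)C(F)(F)F
F6 | step 16 | 8-methyl-8-ene (6α-aroyloxy, 4β-hydroxy) | C1=C(C)C[C@H](OC(=O)c3ccc(O[Si](C(C)C)(C(C)C)C(C)C)c(OC)c3)[C@@H]2[C@](C)(CC[C@@]2(O)C(C)C)C1
F7 | step 16 | 8α,9α-epoxide of F6 | C[C@@]12C[C@H](OC(=O)c4ccc(O[Si](C(C)C)(C(C)C)C(C)C)c(OC)c4)[C@@H]3[C@](C)(CC[C@@]3(O)C(C)C)C[C@@H]1O2
F8 | step 3 | (3S)-6-hydroxy-3-isopropyl-6-methyl-3-(triethylsilyloxy)non-7-ynoic acid (C6 epimers) | CC#CC(C)(O)CC[C@@](O[Si](CC)(CC)CC)(C(C)C)CC(=O)O
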